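## Structural features

1. The target is a 5,7-dihydroxyflavone. Benzo ring A (C4a, C5, C6, C7, C8, C8a) is fused along C4a–C8a to 4-pyranone ring C (O1, C2, C3, C4, C4a, C8a), and C2 carries aryl ring B (C1' to C6').
2. Ring A is hexasubstituted and fully differentiated: C5–OH (hydrogen-bonded to the C4 carbonyl), C6–H, C7–OH, C8–prenyl (3-methylbut-2-enyl), C8a–O1 and C4a–C4.
3. Ring B has a free OH on C3' and is fused through O4' and C5' to a 2,2-dimethyl-2H-pyran (ring D), so the two neighbouring catechol oxygens must be told apart.
4. There is no stereocentre and no stereogenic double bond, so the whole difficulty is regiochemical and chemoselective.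
5. The hardest point is placing prenyl on C8 and not on C6. In every phloroglucinol-type precursor the two carbons are equivalent or nearly so, and a 5-hydroxyflavone can exchange them by opening and reclosure of ring C (Wessely–Moser rearrangement).
6. The fragile groups are the prenyl alkene, which adds O7 under acid to give a chroman, and the ring D alkene. Together they rule out hydrogenolysis, strong protic acid and strong Lewis acid late in the route.
7. The key step exploits the position of C8a, which bears O1 and stands between C8 and C4a. A monocyclic 2-aryl-4-pyranone already holds O1, C2, C3, C4, C4a and C8a, can carry C8 with its prenyl group as a side-chain carbon on C8a, and offers C4a–H as the only carbon on which a new six-membered ring can close.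
8. Ring A can therefore be built last, around a prenyl group whose place next to O1 is fixed by connectivity and not by selectivity.

## Logic of the disconnections

**22 from 21.** The O3'–Si bond and the O7–CH2 bond are cut.
- Reason: the last step must not use acid, Lewis acid, hydrogen or oxidant.
- Gain: both masks fall to fluoride in one operation.
- Demand: both groups must survive every earlier step, and the O7 group must be one that can arrive on a two-carbon alkyne.

**21 from 11 and 15 (key disconnection).** Three bonds of ring A are cut: C4a–C5, C5–C6 and C7–C8.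
- C6 and C7 (with O7) go to 15. C5 (with O5) becomes the carboxyl carbon of 11. C8, C8a and C4a remain in 11 as the side-chain carbon and two ring carbons.
- A bond that is absent from 22, C5–C8, is present in 11, 16, 17 and 18. It is cleaved when the strained four-membered ring of 18 opens.
- In one sentence: ring A is made last, by a ketene/ynol ether benzannulation on 11, a finished 2-aryl-4-pyranone that carries C8, its prenyl group and C5 as a side-chain acid.
- Gain: a hexasubstituted benzo ring is exchanged for a monocyclic acid and a two-carbon piece. The C6/C8 question disappears, because C8 is bonded to C8a before ring A exists.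
- Demand: 17 must form without acid. 15 must add with its CH carbon to the carbonyl carbon of 17. 18 must open so that the heterocycle faces the new ketene, and 19 must close on the C–H carbon of the heterocycle.

**15 from 12 and 13.** The O–C(sp) bond is cut.
- Reason: a fluoride-labile O7 group is needed and the matching alkyne is not sold.
- Gain: two bulk chemicals.
- Demand: the alkoxide of 12 must be captured before it fragments.

**11 from 10.** The C8–C5 bond (side-chain carbon to carboxyl carbon) is cut.
- Reason: the CH2 next to C8a is the vinylogous alpha position of the ring carbonyl and the only acidic site of 10.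
- Gain: the C1 unit comes from a gas.
- Demand: reaction at the exocyclic carbon and gentle handling of an acid that can lose CO2.

**10 from 9.** The O1–C8a bond is cut.
- Reason: a 1,3,5-triketone can lose water in one way only.
- Gain: ring C becomes an open chain.
- Demand: acid mild enough for two alkenes and an aryl silyl ether.

**9 from 5 and 8.** The C2–C3 bond is cut.
- Reason: it joins a non-enolisable ester to a terminal carbanion and is the point of convergence.
- Gain: the ring B/D half and the C3–C8 chain become independent.
- Demand: the second deprotonation of 8 must occur at its methyl end.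

**8 from 6 and 7.** The bond between C8 and the prenyl CH2 is cut.
- Reason: here, on a symmetrical five-carbon diketone, prenylation has no regiochemical alternative.
- Gain: two commodity chemicals.
- Demand: terminal monoalkylation.

**5 from 4, 4 from 3, 3 from 1 and 2.** The O3'–Si bond is cut first. Next come the C5'–C bond and the O4'–C bond of ring D (one sigmatropic cascade), and last the O4'–C bond of the propargyl ether.
- Reason: O4' has one free ortho carbon, so ring D can form only on C5'.
- Gain: ring D and the catechol differentiation come from one selective O-alkylation.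
- Demand: alkylation of the more acidic of the two hydroxyls of 1.

## Other disconnections considered

**Alternative 1:** cut O1–C2 and C2–C3 of ring C. This is the first cut that comes to mind.
- Forward key step: the acetophenone A1 is O-aroylated with the acid chloride A2. A Baker–Venkataraman acyl shift gives the diketone A3, acid closes ring C, and acid removes the acetals.
- The key step builds the easiest ring and leaves the hard part to A1. There the prenyl group must be placed on one of two nearly equivalent ring carbons, against O-alkylation and double alkylation.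
- In A1 the hydroxyl next to the prenyl group, and no other, must also stay free.
- Two acidic operations then act on a prenyl group that sits next to an oxygen, and on a 5-oxygenated flavone that can open and reclose.
- The chosen plan needs no selectivity on ring A and no acid after ring A exists.

**Alternative 2:** cut only the C8–prenyl bond.
- Forward key step: the 5-O-prenyl ether A4 undergoes a Claisen shift to C6 (inverted allyl), then a Cope shift to C8 (normal prenyl).
- The step forms one bond and simplifies nothing else. The whole flavone with O5, O7 and O3' told apart must be made first, and O5 is the least nucleophilic oxygen because of its hydrogen bond.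
- The outcome depends on a race. If enolisation at C6 follows the first shift, the relay stops with the wrong group on the wrong carbon.
- The heat or Lewis acid needed also bears on ring D.

**Alternative 3:** cut C4–C4a, C3–C4 and O1–C2.
- Forward key step: carbonylative Sonogashira coupling of the iodophenol A5, CO and the alkyne A6 with a zerovalent palladium catalyst such as Pd(PPh3)4. This gives the ynone A7, and 6-endo addition of the phenol follows.
- The step is convergent and forms three bonds, but the C6/C8 problem moves unchanged into A5, a pentasubstituted arene that must be iodinated and prenylated at defined positions.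
- Oxidative addition into an electron-rich iodide with two ortho substituents is slow. The 5-exo closure to an aurone competes with the 6-endo mode, and the final acetal removal is again acidic.

Key step: step 9

Remarks on the chemistry. The target has no stereocentre. Compounds 11, 16, 18 and 20 each have one stereocentre, are racemic, and lose it on aromatisation. In the names below Ar stands for 2,2-dimethyl-8-[(triisopropylsilyl)oxy]-2H-chromen-6-yl.

## Steps

**Step 1**
Reactants: 1 methyl 3,4-dihydroxybenzoate; 2 3-chloro-3-methylbut-1-yne
Product: 3 methyl 3-hydroxy-4-[(2-methylbut-3-yn-2-yl)oxy]benzoate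
Conditions: K2CO3 (1.1 equiv), KI (cat.), acetone, reflux
Reagents that add atoms: none
Why: Williamson-type O-alkylation of a phenoxide by a tertiary propargylic chloride; with one equivalent of weak base only the more acidic 4-OH (para to the ester) is ionised, so the ether forms on the future O4'.

**Step 2**
Reactants: 3 methyl 3-hydroxy-4-[(2-methylbut-3-yn-2-yl)oxy]benzoate
Product: 4 methyl 8-hydroxy-2,2-dimethyl-2H-chromene-6-carboxylate
Conditions: N,N-diethylaniline, 190 °C
Reagents that add atoms: none
Why: Aromatic propargyl Claisen rearrangement, then a 1,5-hydrogen shift and an oxa-6π electrocyclisation; the ether oxygen has one free ortho carbon, so ring D can form in one way only and the neighbouring OH stays free.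

**Step 3**
Reactants: 4 methyl 8-hydroxy-2,2-dimethyl-2H-chromene-6-carboxylate
Product: 5 methyl 2,2-dimethyl-8-[(triisopropylsilyl)oxy]-2H-chromene-6-carboxylate
Conditions: iPr3SiCl, imidazole, DMF, rt
Reagents that add atoms: chlorotriisopropylsilane, CC(C)[Si](Cl)(C(C)C)C(C)C
Why: Standard silylation of a phenol; the bulky aryl silyl ether should withstand enolates, amide bases and catalytic acid and falls to fluoride at the end.

**Step 4**
Reactants: 6 pentane-2,4-dione; 7 1-bromo-3-methylbut-2-ene
Product: 8 8-methylnon-7-ene-2,4-dione
Conditions: LiN(iPr)2 (2.1 equiv), THF, 0 °C; 7, 0 °C; 1 M HCl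
Reagents that add atoms: none
Why: Gamma-alkylation of a beta-diketone dianion; the terminal carbanion is the more reactive site and displaces the primary allylic bromide by SN2, and the symmetry of 6 leaves no regiochemical choice.

**Step 5**
Reactants: 5 methyl 2,2-dimethyl-8-[(triisopropylsilyl)oxy]-2H-chromene-6-carboxylate; 8 8-methylnon-7-ene-2,4-dione
Product: 9 1-Ar-9-methyldec-8-ene-1,3,5-trione
Conditions: 8 (2 equiv), LiN(iPr)2 (4 equiv), THF, −78 to 0 °C; 5, 0 °C to rt; 1 M HCl
Reagents that add atoms: none
Why: Claisen-type aroylation of a beta-diketone dianion by a non-enolisable aromatic ester; the second deprotonation of 8 should take the less hindered methyl group, and the excess dianion absorbs the acidic proton of 9.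

**Step 6**
Reactants: 9 1-Ar-9-methyldec-8-ene-1,3,5-trione
Product: 10 2-Ar-6-(4-methylpent-3-en-1-yl)-4H-pyran-4-one
Conditions: p-TsOH·H2O (10 mol %), 4 Å molecular sieves, toluene, 70 °C
Reagents that add atoms: none
Why: Acid-catalysed cyclodehydration of a 1,3,5-triketone to a 4-pyranone, for which only one ring is possible; isolated trisubstituted alkenes and 2,2-dimethylchromenes tolerate catalytic sulfonic acid in warm arene solvents, as in routine ketalisations and chromanol dehydrations.

**Step 7**
Reactants: 10 2-Ar-6-(4-methylpent-3-en-1-yl)-4H-pyran-4-one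
Product: 11 2-(6-Ar-4-oxo-4H-pyran-2-yl)-5-methylhex-4-enoic acid (racemic)
Conditions: LiN(iPr)2 (1.1 equiv), THF, −78 °C; dry CO2, −78 to −20 °C; cold 0.5 M HCl to pH 3
Reagents that add atoms: carbon dioxide, O=C=O
Why: Lateral (vinylogous) deprotonation of a 2-alkyl-4-pyranone and carboxylation at the exocyclic carbon, which restores the conjugated ring; the new stereocentre is racemic and disappears in step 9.

**Step 8**
Reactants: 12 2-(trimethylsilyl)ethanol; 13 trichloroethene
Product: 15 [2-(ethynyloxy)ethyl]trimethylsilane, via dichlorovinyl ether 14 (not isolated)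
Conditions: KH, THF, 0 °C; 13, −50 °C to rt; n-BuLi (2.4 equiv), −78 to −40 °C; H2O, −78 °C
Reagents that add atoms: none
Why: Dichlorovinyl ether route to terminal ynol ethers; the alkoxide adds anti to dichloroacetylene formed in the flask from 13 and gives (E)-14, n-BuLi then effects dehydrochlorination and chlorine–lithium exchange, and water protonates the acetylide salt of 15.

**Step 9**
Reactants: 11 2-(6-Ar-4-oxo-4H-pyran-2-yl)-5-methylhex-4-enoic acid; 15 [2-(ethynyloxy)ethyl]trimethylsilane
Product: 21 2-Ar-5-hydroxy-8-(3-methylbut-2-en-1-yl)-7-[2-(trimethylsilyl)ethoxy]-4H-chromen-4-one, via acid chloride 16 (not isolated), via ketene 17 (not isolated), via cyclobutenone 18 (not isolated), via dienylketene 19 (not isolated), via cyclohexadienone 20 (not isolated)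
Conditions: Me2C=C(Cl)NMe2 (1.05 equiv), CH2Cl2, 0 °C; evaporate; 15 (2 equiv), Et3N (slow addition), toluene, 0 °C to rt; filter, strip excess 15; toluene (0.01 M), 110 °C
Reagents that add atoms: none
Why: Neutral chlorination gives 16, Et3N removes its doubly activated alpha hydrogen to give the conjugated ketene 17, and the nucleophilic CH carbon of 15 attacks the ketene carbonyl carbon, after which the zwitterion collapses to the 3-alkoxycyclobutenone 18, the regiochemistry being set by the polarity of both partners. At 110 °C release of ring strain drives a conrotatory 4π opening of 18 that cleaves the temporary C5–C8 bond, and the (E)-dienylketene 19 closes by a disrotatory 6π electrocyclisation between the ketene carbon (C5) and the pyranone C–H carbon (C4a) to 20, which enolises irreversibly to the hydrogen-bonded 5-phenol 21. This is the Danheiser benzannulation (a conjugated ketene plus a heterosubstituted alkyne), known for vinyl-, aryl- and heteroaryl-ketenes, and here the C4a=C8a bond of a weakly aromatic 4-pyranone plays the vinyl part. The only ring that stays closed is ring A, six-membered and carbocyclic, closed by 6π electrocyclisation, whereas the four-membered ring is closed by [2+2] cycloaddition and opened again. The stereocentres of 18 and 20 are racemic and transient, so no stereocontrol is needed. The selectivity needed is regiochemical, prenyl next to C8a–O1, and it is secured because C8 is bonded to C8a before the ring exists and because the heterocycle offers a single carbon next to the side chain. The 4π opening must turn the pyranonyl group toward the ketene, which is favoured because the alkyl group has the stronger outward preference, because the opening is reversible and because only 19 is drained by aromatisation. A direct vinylogous collapse of the zwitterion on C4a (formal [4+2]) would only exchange which of O5 and O7 bears the silylethyl group, a difference that step 10 erases.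

**Step 10**
Reactants: 21 2-Ar-5-hydroxy-8-(3-methylbut-2-en-1-yl)-7-[2-(trimethylsilyl)ethoxy]-4H-chromen-4-one
Product: 22 5,7-dihydroxy-2-(8-hydroxy-2,2-dimethyl-2H-chromen-6-yl)-8-(3-methylbut-2-en-1-yl)-4H-chromen-4-one (target)
Conditions: Bu4NF (4 equiv), THF, 0 to 45 °C; AcOH quench
Reagents that add atoms: none
Why: Fluoride cleaves the aryl silyl ether at silicon and triggers beta-fragmentation of the 2-(trimethylsilyl)ethyl ether with loss of ethene, helped by the low pKa of the 7-phenol of a flavone; no acid, Lewis acid or hydrogen touches the prenyl and ring D alkenes.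

## Compound list

1 | methyl 3,4-dihydroxybenzoate | COC(=O)c1ccc(O)c(O)c1 | starting material
2 | 3-chloro-3-methylbut-1-yne | C#CC(C)(C)Cl | starting material
3 | methyl 3-hydroxy-4-[(2-methylbut-3-yn-2-yl)oxy]benzoate | COC(=O)c1ccc(OC(C)(C)C#C)c(O)c1 | intermediate
4 | methyl 8-hydroxy-2,2-dimethyl-2H-chromene-6-carboxylate | COC(=O)c1cc(O)c2c(c1)C=CC(C)(C)O2 | intermediate
5 | methyl 2,2-dimethyl-8-[(triisopropylsilyl)oxy]-2H-chromene-6-carboxylate | COC(=O)c1cc(O[Si](C(C)C)(C(C)C)C(C)C)c2c(c1)C=CC(C)(C)O2 | intermediate
6 | pentane-2,4-dione | CC(=O)CC(C)=O | starting material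
7 | 1-bromo-3-methylbut-2-ene | CC(C)=CCBr | starting material
8 | 8-methylnon-7-ene-2,4-dione | CC(=O)CC(=O)CCC=C(C)C | intermediate
9 | 1-Ar-9-methyldec-8-ene-1,3,5-trione | CC(C)=CCCC(=O)CC(=O)CC(=O)c1cc(O[Si](C(C)C)(C(C)C)C(C)C)c2c(c1)C=CC(C)(C)O2 | intermediate
10 | 2-Ar-6-(4-methylpent-3-en-1-yl)-4H-pyran-4-one | CC(C)=CCCc1cc(=O)cc(-c2cc(O[Si](C(C)C)(C(C)C)C(C)C)c3c(c2)C=CC(C)(C)O3)o1 | intermediate
11 | 2-(6-Ar-4-oxo-4H-pyran-2-yl)-5-methylhex-4-enoic acid (racemic) | CC(C)=CCC(C(=O)O)c1cc(=O)cc(-c2cc(O[Si](C(C)C)(C(C)C)C(C)C)c3c(c2)C=CC(C)(C)O3)o1 | intermediate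
12 | 2-(trimethylsilyl)ethanol | C[Si](C)(C)CCO | starting material
13 | trichloroethene | ClC=C(Cl)Cl | starting material
14 | (E)-{2-[(1,2-dichlorovinyl)oxy]ethyl}trimethylsilane | C[Si](C)(C)CCO/C(Cl)=C\Cl | intermediate
15 | [2-(ethynyloxy)ethyl]trimethylsilane | C#COCC[Si](C)(C)C | intermediate
16 | 2-(6-Ar-4-oxo-4H-pyran-2-yl)-5-methylhex-4-enoyl chloride (racemic) | CC(C)=CCC(C(=O)Cl)c1cc(=O)cc(-c2cc(O[Si](C(C)C)(C(C)C)C(C)C)c3c(c2)C=CC(C)(C)O3)o1 | intermediate
17 | 2-(6-Ar-4-oxo-4H-pyran-2-yl)-5-methylhexa-1,4-dien-1-one (ketene) | CC(C)=CCC(=C=O)c1cc(=O)cc(-c2cc(O[Si](C(C)C)(C(C)C)C(C)C)c3c(c2)C=CC(C)(C)O3)o1 | intermediate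
18 | 4-(3-methylbut-2-en-1-yl)-4-(6-Ar-4-oxo-4H-pyran-2-yl)-3-[2-(trimethylsilyl)ethoxy]cyclobut-2-en-1-one (racemic) | CC(C)=CCC1(C(=O)C=C1OCC[Si](C)(C)C)c1cc(=O)cc(-c2cc(O[Si](C(C)C)(C(C)C)C(C)C)c3c(c2)C=CC(C)(C)O3)o1 | intermediate
19 | (3E)-4-(6-Ar-4-oxo-4H-pyran-2-yl)-7-methyl-3-[2-(trimethylsilyl)ethoxy]octa-1,3,6-trien-1-one | O=C=C/C(OCC[Si](C)(C)C)=C(/CC=C(C)C)c1cc(=O)cc(-c2cc(O[Si](C(C)C)(C(C)C)C(C)C)c3c(c2)C=CC(C)(C)O3)o1 | intermediate
20 | 2-Ar-8-(3-methylbut-2-en-1-yl)-7-[2-(trimethylsilyl)ethoxy]-4aH-chromene-4,5-dione (racemic) | CC(C)=CCC1=C2OC(c3cc(O[Si](C(C)C)(C(C)C)C(C)C)c4c(c3)C=CC(C)(C)O4)=CC(=O)C2C(=O)C=C1OCC[Si](C)(C)C | intermediate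
21 | 2-Ar-5-hydroxy-8-(3-methylbut-2-en-1-yl)-7-[2-(trimethylsilyl)ethoxy]-4H-chromen-4-one | CC(C)=CCc1c(OCC[Si](C)(C)C)cc(O)c2c(=O)cc(-c3cc(O[Si](C(C)C)(C(C)C)C(C)C)c4c(c3)C=CC(C)(C)O4)oc12 | intermediate
22 | 5,7-dihydroxy-2-(8-hydroxy-2,2-dimethyl-2H-chromen-6-yl)-8-(3-methylbut-2-en-1-yl)-4H-chromen-4-one | CC(C)=CCc1c(O)cc(O)c2c(=O)cc(-c3cc(O)c4c(c3)C=CC(C)(C)O4)oc12 | target

## Step count and least certain steps

Total step count: 10. Longest linear sequence: 8 (steps 1, 2, 3, 5, 6, 7, 9, 10).

**Step 9 (key step).**
- Most likely failure: the four-membered ring opens with the pyranonyl group turned outward. The ketene is then consumed by the neighbouring prenyl alkene (intramolecular [2+2]) or by a 1,5-hydrogen shift before it can revert.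
- A slow 6π closure onto the heterocycle would also leave time for ketene dimerisation. Hydrogen chloride from the ammonium salt can add to the ynol ether.
- Fallback: it sets out from 11 and replaces the cycloaddition by a polyketide-type folding in which the geometry is set by keto–enol equilibrium and not by torquoselectivity. Coupling of 11 with Meldrum's acid (EDC, DMAP, CH2Cl2) would give the acyl Meldrum's acid F1.
- Thermolysis in dilute toluene at 110 °C would expel acetone and CO2 to give the acylketene F2. Its enol is the free-hydroxyl counterpart of 19 and should close on C4a in the same way, giving the 3'-O-silyl ether of the target F3.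
- Bu4NF buffered with AcOH then brings the sequence back to the route at 22. The closest analogy is the thermolysis of aminomethylene Meldrum's acids to 4-quinolones by ketene electrocyclisation.

**Step 7.**
- Most likely failure: loss of CO2 from the vinylogous beta-keto acid during acidification and drying. Incomplete lateral deprotonation of a secondary position is also possible.
- Fallback: it sets out from 10 and never forms the free acid. The lithiated species is trapped with allyl chloroformate to give the allyl ester F4, which can be purified and stored.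
- Pd(PPh3)4 (zerovalent palladium) and potassium 2-ethylhexanoate transfer the allyl group and precipitate the potassium carboxylate F5.
- (COCl)2 on the dry salt would give the acid chloride without any hydrogen chloride, and the sequence comes back to the route at 16.

**Step 8.**
- Most likely failure: Peterson-type fragmentation of the beta-silyl alkoxide (loss of ethene) before it is captured. The volatile product can also be lost on isolation.
- Fallback: it sets out from 11 and uses commercial ethoxyacetylene in place of 15 under the conditions of step 9, which would give the 7-O-ethyl-3'-O-silyl flavone F6.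
- Bu4NF removes the silyl group to give the 7-O-ethyl ether of the target F7.
- NaSEt in DMF at 110 °C then cleaves the ethyl ether by SN2 attack on carbon, a mechanism that leaves both alkenes alone. The sequence comes back to the route at 22.

**Step 5.**
- Most likely failure: partial second deprotonation of 8 at its internal CH2, which leads to branched acylation. O-acylation is also possible.
- Fallback: it sets out from 5 and 6 and reverses the order of bond formation, so that the dianion is that of a symmetrical diketone. Aroylation of the dianion of 6 with 5 would give the methyl triketone F8.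
- p-TsOH closes F8 to the 6-methylpyranone F9.
- Lateral lithiation with LiN(iPr)2 and alkylation with 7 bring the sequence back to the route at 10.

## Further compounds

F1 | step 9 | 5-[1-hydroxy-2-(6-Ar-4-oxo-4H-pyran-2-yl)-5-methylhex-4-en-1-ylidene]-2,2-dimethyl-1,3-dioxane-4,6-dione | CC(C)=CCC(C(O)=C1C(=O)OC(C)(C)OC1=O)c1cc(=O)cc(-c2cc(O[Si](C(C)C)(C(C)C)C(C)C)c3c(c2)C=CC(C)(C)O3)o1
F2 | step 9 | 4-(6-Ar-4-oxo-4H-pyran-2-yl)-7-methylocta-1,6-diene-1,3-dione (acylketene) | CC(C)=CCC(C(=O)C=C=O)c1cc(=O)cc(-c2cc(O[Si](C(C)C)(C(C)C)C(C)C)c3c(c2)C=CC(C)(C)O3)o1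
F3 | step 9 | 2-Ar-5,7-dihydroxy-8-(3-methylbut-2-en-1-yl)-4H-chromen-4-one | CC(C)=CCc1c(O)cc(O)c2c(=O)cc(-c3cc(O[Si](C(C)C)(C(C)C)C(C)C)c4c(c3)C=CC(C)(C)O4)oc12
F4 | step 7 | allyl 2-(6-Ar-4-oxo-4H-pyran-2-yl)-5-methylhex-4-enoate | CC(C)=CCC(C(=O)OCC=C)c1cc(=O)cc(-c2cc(O[Si](C(C)C)(C(C)C)C(C)C)c3c(c2)C=CC(C)(C)O3)o1
F5 | step 7 | potassium 2-(6-Ar-4-oxo-4H-pyran-2-yl)-5-methylhex-4-enoate | CC(C)=CCC(C(=O)[O-])c1cc(=O)cc(-c2cc(O[Si](C(C)C)(C(C)C)C(C)C)c3c(c2)C=CC(C)(C)O3)o1.[K+]
F6 | step 8 | 2-Ar-7-ethoxy-5-hydroxy-8-(3-methylbut-2-en-1-yl)-4H-chromen-4-one | CCOc1cc(O)c2c(=O)cc(-c3cc(O[Si](C(C)C)(C(C)C)C(C)C)c4c(c3)C=CC(C)(C)O4)oc2c1CC=C(C)C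
F7 | step 8 | 7-ethoxy-5-hydroxy-2-(8-hydroxy-2,2-dimethyl-2H-chromen-6-yl)-8-(3-methylbut-2-en-1-yl)-4H-chromen-4-one | CCOc1cc(O)c2c(=O)cc(-c3cc(O)c4c(c3)C=CC(C)(C)O4)oc2c1CC=C(C)C
F8 | step 5 | 1-Ar-hexane-1,3,5-trione | CC(=O)CC(=O)CC(=O)c1cc(O[Si](C(C)C)(C(C)C)C(C)C)c2c(c1)C=CC(C)(C)O2
F9 | step 5 | 2-Ar-6-methyl-4H-pyran-4-one | Cc1cc(=O)cc(-c2cc(O[Si](C(C)C)(C(C)C)C(C)C)c3c(c2)C=CC(C)(C)O3)o1
A1 | alternative 1 | 1-[2-hydroxy-4,6-bis(methoxymethoxy)-3-(3-methylbut-2-en-1-yl)phenyl]ethan-1-one | CC(=O)c1c(O)c(CC=C(C)C)c(OCOC)cc1OCOC
A2 | alternative 1 | 8-(methoxymethoxy)-2,2-dimethyl-2H-chromene-6-carbonyl chloride | COCOc1cc(C(=O)Cl)cc2c1OC(C)(C)C=C2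
A3 | alternative 1 | 1-[2-hydroxy-4,6-bis(methoxymethoxy)-3-(3-methylbut-2-en-1-yl)phenyl]-3-[8-(methoxymethoxy)-2,2-dimethyl-2H-chromen-6-yl]propane-1,3-dione | COCOc1cc(OCOC)c(C(=O)CC(=O)c2cc(OCOC)c3c(c2)C=CC(C)(C)O3)c(O)c1CC=C(C)C
A4 | alternative 2 | 7-(methoxymethoxy)-2-[8-(methoxymethoxy)-2,2-dimethyl-2H-chromen-6-yl]-5-[(3-methylbut-2-en-1-yl)oxy]-4H-chromen-4-one | CC(C)=CCOc1cc(OCOC)cc2oc(-c3cc(OCOC)c4c(c3)C=CC(C)(C)O4)cc(=O)c12
A5 | alternative 3 | 2-iodo-3,5-bis(methoxymethoxy)-6-(3-methylbut-2-en-1-yl)phenol | CC(C)=CCc1c(O)c(I)c(OCOC)cc1OCOC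
A6 | alternative 3 | 6-ethynyl-8-(methoxymethoxy)-2,2-dimethyl-2H-chromene | C#Cc1cc(OCOC)c2c(c1)C=CC(C)(C)O2
A7 | alternative 3 | 1-[2-hydroxy-4,6-bis(methoxymethoxy)-3-(3-methylbut-2-en-1-yl)phenyl]-3-[8-(methoxymethoxy)-2,2-dimethyl-2H-chromen-6-yl]prop-2-yn-1-one | COCOc1cc(OCOC)c(C(=O)C#Cc2cc(OCOC)c3c(c2)C=CC(C)(C)O3)c(O)c1CC=C(C)C
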